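**Plan**
- Retrosynthesis: after removal of three benzyl ethers and one acetonide, ring C is opened at O1–C8a, C4–C4a and O1–C2. This gives a 3,5-bis(benzyloxy)benzyne (ring A) and a ring B arylpropiolic acid.
- Enabling feature: in ring A, C8a (bonded to O1) and C4a (bonded to the C4 carbonyl) are neighbours and C4a is flanked by oxygenated C5. This is the pattern left when a carboxylic acid adds across a 3,5-dioxygenated benzyne.
- The acid is cut further at C3–C4 (CO2), C1'–C2 (Sonogashira coupling on the aryl bromide), C7''–C8'' (aldol) and O–C8'' (phenol alkylation).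
- Forward: the side chain is built on the ring B bromophenol, the alkyne and carboxyl group are added, ring C is closed onto the aryne in one step, and the protecting groups come off last.
- Stereochemistry: C7'' and C8'' are set together in one Evans syn aldol under control of (R)-4-benzyl-2-oxazolidinone; no later step touches them.

Key step: step 11

Assumption: the boron enolate of the aryloxyacetyl imide reacts with the usual Evans sense (as alkoxyacetyl imides do), so the (R)-auxiliary gives the syn pair that is (7''S,8''S), i.e. threo, after reduction.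

**Step 1**
Reactants: 1 3,5-bis(benzyloxy)phenol
Product: 2 3,5-bis(benzyloxy)-2-bromophenol
Conditions: NBS, i-Pr2NH (cat.), CH2Cl2, −78 → 0 °C
Reagents that add atoms: N-bromosuccinimide, O=C1CCC(=O)N1Br
Why: Amine-catalysed electrophilic aromatic bromination, in which the N-bromoamine is held by hydrogen bonding to the phenolic OH and should deliver bromine to the equivalent C2/C6 positions rather than to C4, which lies between two benzyloxy groups.

**Step 2**
Reactants: 2 3,5-bis(benzyloxy)-2-bromophenol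
Product: 5 3,5-bis(benzyloxy)-2-(trimethylsilyl)phenyl trifluoromethanesulfonate, via aryl trimethylsilyl ether 3 (not isolated), via lithium 2-silylphenoxide 4 (not isolated)
Conditions: HMDS, THF, 65 °C; evaporate; n-BuLi, THF, −78 °C; Tf2O, −78 → 0 °C
Reagents that add atoms: hexamethyldisilazane, C[Si](C)(C)N[Si](C)(C)C; trifluoromethanesulfonic anhydride, O=S(=O)(OS(=O)(=O)C(F)(F)F)C(F)(F)F
Why: O-silylation, bromine–lithium exchange (far faster at −78 °C than deprotonation of the benzylic CH2 groups), anionic 1,3 O-to-C silyl migration (retro-Brook rearrangement) and O-triflation of the phenoxide form the standard one-flask route to ortho-silylaryl triflates.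

**Step 3**
Reactants: 6 4-bromo-2,6-dimethoxyphenol
Product: 8 2-(4-bromo-2,6-dimethoxyphenoxy)acetic acid, via ethyl aryloxyacetate 7 (not isolated)
Conditions: BrCH2CO2Et, K2CO3, DMF, 60 °C; then aq. NaOH, rt; HCl work-up
Reagents that add atoms: ethyl bromoacetate, BrCC(=O)OCC; sodium hydroxide, [Na+].[OH-]
Why: Williamson ether synthesis of the phenoxide with an activated primary bromide, followed by saponification of the ester in the same flask; neither affects the aryl bromide or the methyl ethers.

**Step 4**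
Reactants: 8 2-(4-bromo-2,6-dimethoxyphenoxy)acetic acid; 9 (R)-4-benzyl-2-oxazolidinone
Product: 11 (R)-4-benzyl-3-[2-(4-bromo-2,6-dimethoxyphenoxy)acetyl]oxazolidin-2-one, via mixed pivalic anhydride 10 (not isolated)
Conditions: PivCl, Et3N, THF, −20 °C; then 9, LiCl, rt
Reagents that add atoms: none
Why: N-acylation of the oxazolidinone through the mixed pivalic anhydride with LiCl activation, the unhindered aryloxyacetyl carbonyl being attacked in preference to the pivaloyl carbonyl.

**Step 5**
Reactants: 11 (R)-4-benzyl-3-[2-(4-bromo-2,6-dimethoxyphenoxy)acetyl]oxazolidin-2-one; 12 4-(benzyloxy)benzaldehyde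
Product: 14 (4R)-4-benzyl-3-[(2R,3S)-3-[4-(benzyloxy)phenyl]-2-(4-bromo-2,6-dimethoxyphenoxy)-3-hydroxypropanoyl]oxazolidin-2-one, via Z-boron enolate 13 (not isolated)
Conditions: Bu2BOTf, Et3N, CH2Cl2, −78 → 0 °C; 12, −78 → 0 °C; H2O2, pH 7 buffer, MeOH, 0 °C
Reagents that add atoms: none
Why: Evans syn aldol reaction, in which soft enolisation gives the Z-boron enolate and the aldehyde adds through a closed Zimmerman–Traxler chair on the enolate face away from the benzyl group of the (R)-auxiliary, setting C8'' and C7'' together as the syn (threo) pair, (2R,3S) in the imide.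

**Step 6**
Reactants: 14 the aldol adduct
Product: 15 (1S,2S)-1-[4-(benzyloxy)phenyl]-2-(4-bromo-2,6-dimethoxyphenoxy)propane-1,3-diol
Conditions: LiBH4, MeOH (1 equiv), THF, 0 °C
Reagents that add atoms: none
Why: Reductive cleavage of the N-acyloxazolidinone by LiBH4 at the exocyclic carbonyl releases the 1,3-diol and the auxiliary without touching either stereocentre (the aryloxy carbon becomes S only because CH2OH ranks below the carbinol carbon).

**Step 7**
Reactants: 15 the (1S,2S)-diol
Product: 16 (4S,5S)-4-[4-(benzyloxy)phenyl]-5-(4-bromo-2,6-dimethoxyphenoxy)-2,2-dimethyl-1,3-dioxane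
Conditions: Me2C(OMe)2, PPTS (cat.), acetone, rt
Reagents that add atoms: 2,2-dimethoxypropane, COC(C)(C)OC
Why: Acid-catalysed transketalisation closes the six-membered isopropylidene acetal (a cis-4,5-disubstituted 1,3-dioxane), and PPTS is too weak to ionise the electron-rich benzylic carbinol.

**Step 8**
Reactants: 16 the bromo acetonide
Product: 17 [(4-{[(4S,5S)-4-[4-(benzyloxy)phenyl]-2,2-dimethyl-1,3-dioxan-5-yl]oxy}-3,5-dimethoxyphenyl)ethynyl]trimethylsilane
Conditions: HC≡CSiMe3, PdCl2(PhCN)2 (cat.), t-Bu3P·HBF4, CuI, i-Pr2NH, dioxane, rt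
Reagents that add atoms: ethynyltrimethylsilane, C#C[Si](C)(C)C
Why: Sonogashira coupling, in which the bulky electron-rich phosphine lets zerovalent palladium insert into the alkoxy-substituted aryl bromide at ambient temperature while the acetal and benzyl ether are inert to the amine base.

**Step 9**
Reactants: 17 the silyl alkyne
Product: 18 (4S,5S)-4-[4-(benzyloxy)phenyl]-5-(4-ethynyl-2,6-dimethoxyphenoxy)-2,2-dimethyl-1,3-dioxane
Conditions: K2CO3, MeOH–THF, rt
Reagents that add atoms: none
Why: Base-catalysed methanolysis of the alkynyl C–Si bond (protodesilylation), which leaves the acetonide and all ethers alone.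

**Step 10**
Reactants: 18 the terminal alkyne
Product: 20 3-(4-{[(4S,5S)-4-[4-(benzyloxy)phenyl]-2,2-dimethyl-1,3-dioxan-5-yl]oxy}-3,5-dimethoxyphenyl)prop-2-ynoic acid, via lithium acetylide 19 (not isolated)
Conditions: n-BuLi, THF, −78 °C; CO2, −78 → 0 °C; cold dilute HCl to pH 2, extract at once
Reagents that add atoms: carbon dioxide, O=C=O
Why: Deprotonation of the terminal alkyne, by far the most acidic site, and carboxylation of the lithium acetylide with CO2; the brief cold acidification spares the acetonide.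

**Step 11**
Reactants: 5 3,5-bis(benzyloxy)-2-(trimethylsilyl)phenyl trifluoromethanesulfonate; 20 the arylpropiolic acid
Product: 23 5,7-bis(benzyloxy)-2-(4-{[(4S,5S)-4-[4-(benzyloxy)phenyl]-2,2-dimethyl-1,3-dioxan-5-yl]oxy}-3,5-dimethoxyphenyl)-4H-chromen-4-one, via 3,5-bis(benzyloxy)benzyne 21 (not isolated), via cesium ortho-acylphenoxide 22 (not isolated)
Conditions: CsF, THF, 125 °C, sealed tube
Reagents that add atoms: none
Why: CsF strips the silyl group from 5 and triflate departs, giving aryne 21, whose strained bond is polarised by the inductive pull of the benzyloxy group on the flanking carbon (future C5): the carboxylate oxygen of 20 therefore adds at the far terminus (future C8a) and the resulting aryl anion sits at C4a, ortho to that benzyloxy group. This anion attacks its own ester carbonyl through a strained four-membered alkoxide whose collapse transfers the acyl group to carbon (C4–C4a) and frees phenoxide 22, which then undergoes 6-endo-dig oxa-Michael addition to the aryl-substituted alkyne carbon (O1–C2) to close ring C, with protonation at C3. The nearest precedent is the CsF-promoted insertion of arynes into the C–O bond of carboxylic acids, known to give ortho-hydroxyaryl ketones and, from arylpropiolic acids, flavones. No stereocentre is created, and C7'' and C8'' lie in the dioxane far from any basic or electrophilic site. Two selectivities are needed: the site of carboxylate attack on the aryne, fixed by the benzyloxy group adjacent to the triple bond, and six- over five-membered closure, fixed by the polarisation of the ynone towards its aryl-bearing carbon; heating in THF favours acyl transfer over simple protonation of the aryl anion.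

**Step 12**
Reactants: 23 the tribenzyl acetonide flavone
Product: 24 5,7-bis(benzyloxy)-2-(4-{[(1S,2S)-1-[4-(benzyloxy)phenyl]-1,3-dihydroxypropan-2-yl]oxy}-3,5-dimethoxyphenyl)-4H-chromen-4-one
Conditions: AcOH–H2O (4:1), 40 °C
Reagents that add atoms: none
Why: Acid-catalysed hydrolysis of the isopropylidene acetal in aqueous acetic acid is mild enough for the benzyl and methyl ethers, the 8''-O-4' ether and the flavone, and the still benzylated 4''-oxygen keeps the C7'' carbinol from ionising.

**Step 13**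
Reactants: 24 the tribenzyl diol
Product: 25 (−)-(7''S,8''S)-4'',5,7-trihydroxy-3',5'-dimethoxy-4',8''-oxyflavonolignan-7'',9''-diol
Conditions: H2 (1 atm), Pd/C, EtOAc–MeOH, rt
Reagents that add atoms: none
Why: Catalytic hydrogenolysis of the three aryl benzyl ethers over Pd/C under neutral conditions should be much faster than hydrogenolysis of the secondary benzylic alcohol or saturation of the chromone C2–C3 double bond, and it does not touch C7'' or C8''.

**Compound list**
1 | 3,5-bis(benzyloxy)phenol | Oc1cc(OCc2ccccc2)cc(OCc2ccccc2)c1 | starting material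
2 | 3,5-bis(benzyloxy)-2-bromophenol | Oc1cc(OCc2ccccc2)cc(OCc2ccccc2)c1Br | intermediate
3 | [3,5-bis(benzyloxy)-2-bromophenoxy]trimethylsilane | C[Si](C)(C)Oc1cc(OCc2ccccc2)cc(OCc2ccccc2)c1Br | intermediate
4 | lithium 3,5-bis(benzyloxy)-2-(trimethylsilyl)phenoxide | [Li+].[O-]c1cc(OCc2ccccc2)cc(OCc2ccccc2)c1[Si](C)(C)C | intermediate
5 | 3,5-bis(benzyloxy)-2-(trimethylsilyl)phenyl trifluoromethanesulfonate | C[Si](C)(C)c1c(OS(=O)(=O)C(F)(F)F)cc(OCc2ccccc2)cc1OCc1ccccc1 | intermediate
6 | 4-bromo-2,6-dimethoxyphenol | COc1cc(Br)cc(OC)c1O | starting material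
7 | ethyl 2-(4-bromo-2,6-dimethoxyphenoxy)acetate | CCOC(=O)COc1c(OC)cc(Br)cc1OC | intermediate
8 | 2-(4-bromo-2,6-dimethoxyphenoxy)acetic acid | OC(=O)COc1c(OC)cc(Br)cc1OC | intermediate
9 | (R)-4-benzyl-2-oxazolidinone | O=C1N[C@H](Cc2ccccc2)CO1 | starting material
10 | 2-(4-bromo-2,6-dimethoxyphenoxy)acetic pivalic anhydride | CC(C)(C)C(=O)OC(=O)COc1c(OC)cc(Br)cc1OC | intermediate
11 | (R)-4-benzyl-3-[2-(4-bromo-2,6-dimethoxyphenoxy)acetyl]oxazolidin-2-one | O=C(COc1c(OC)cc(Br)cc1OC)N1[C@H](Cc2ccccc2)COC1=O | intermediate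
12 | 4-(benzyloxy)benzaldehyde | O=Cc1ccc(OCc2ccccc2)cc1 | starting material
13 | (Z)-dibutylboron enolate of 11 | CCCCB(CCCC)O/C(=C\Oc1c(OC)cc(Br)cc1OC)N1[C@H](Cc2ccccc2)COC1=O | intermediate
14 | (4R)-4-benzyl-3-[(2R,3S)-3-[4-(benzyloxy)phenyl]-2-(4-bromo-2,6-dimethoxyphenoxy)-3-hydroxypropanoyl]oxazolidin-2-one | COc1cc(Br)cc(OC)c1O[C@@H](C(=O)N2[C@H](Cc3ccccc3)COC2=O)[C@@H](O)c1ccc(OCc2ccccc2)cc1 | intermediate
15 | (1S,2S)-1-[4-(benzyloxy)phenyl]-2-(4-bromo-2,6-dimethoxyphenoxy)propane-1,3-diol | COc1cc(Br)cc(OC)c1O[C@@H](CO)[C@@H](O)c1ccc(OCc2ccccc2)cc1 | intermediate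
16 | (4S,5S)-4-[4-(benzyloxy)phenyl]-5-(4-bromo-2,6-dimethoxyphenoxy)-2,2-dimethyl-1,3-dioxane | COc1cc(Br)cc(OC)c1O[C@@H](COC2(C)C)[C@@H](O2)c1ccc(OCc2ccccc2)cc1 | intermediate
17 | [(4-{[(4S,5S)-4-[4-(benzyloxy)phenyl]-2,2-dimethyl-1,3-dioxan-5-yl]oxy}-3,5-dimethoxyphenyl)ethynyl]trimethylsilane | COc1cc(C#C[Si](C)(C)C)cc(OC)c1O[C@@H](COC2(C)C)[C@@H](O2)c1ccc(OCc2ccccc2)cc1 | intermediate
18 | (4S,5S)-4-[4-(benzyloxy)phenyl]-5-(4-ethynyl-2,6-dimethoxyphenoxy)-2,2-dimethyl-1,3-dioxane | COc1cc(C#C)cc(OC)c1O[C@@H](COC2(C)C)[C@@H](O2)c1ccc(OCc2ccccc2)cc1 | intermediate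
19 | lithium acetylide of 18 | [Li]C#Cc1cc(OC)c(O[C@@H](COC2(C)C)[C@@H](O2)c2ccc(OCc3ccccc3)cc2)c(OC)c1 | intermediate
20 | 3-(4-{[(4S,5S)-4-[4-(benzyloxy)phenyl]-2,2-dimethyl-1,3-dioxan-5-yl]oxy}-3,5-dimethoxyphenyl)prop-2-ynoic acid | OC(=O)C#Cc1cc(OC)c(O[C@@H](COC2(C)C)[C@@H](O2)c2ccc(OCc3ccccc3)cc2)c(OC)c1 | intermediate
21 | 3,5-bis(benzyloxy)benzyne | C1#CC(OCc2ccccc2)=CC(OCc2ccccc2)=C1 | intermediate
22 | cesium 3,5-bis(benzyloxy)-2-[3-(4-{[(4S,5S)-4-[4-(benzyloxy)phenyl]-2,2-dimethyl-1,3-dioxan-5-yl]oxy}-3,5-dimethoxyphenyl)prop-2-ynoyl]phenoxide | [Cs+].[O-]c1cc(OCc2ccccc2)cc(OCc2ccccc2)c1C(=O)C#Cc1cc(OC)c(O[C@@H](COC2(C)C)[C@@H](O2)c2ccc(OCc3ccccc3)cc2)c(OC)c1 | intermediate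
23 | 5,7-bis(benzyloxy)-2-(4-{[(4S,5S)-4-[4-(benzyloxy)phenyl]-2,2-dimethyl-1,3-dioxan-5-yl]oxy}-3,5-dimethoxyphenyl)-4H-chromen-4-one | COc1cc(-c2cc(=O)c3c(OCc4ccccc4)cc(OCc4ccccc4)cc3o2)cc(OC)c1O[C@@H](COC1(C)C)[C@@H](O1)c1ccc(OCc2ccccc2)cc1 | intermediate
24 | 5,7-bis(benzyloxy)-2-(4-{[(1S,2S)-1-[4-(benzyloxy)phenyl]-1,3-dihydroxypropan-2-yl]oxy}-3,5-dimethoxyphenyl)-4H-chromen-4-one | COc1cc(-c2cc(=O)c3c(OCc4ccccc4)cc(OCc4ccccc4)cc3o2)cc(OC)c1O[C@@H](CO)[C@@H](O)c1ccc(OCc2ccccc2)cc1 | intermediate
25 | (−)-(7''S,8''S)-4'',5,7-trihydroxy-3',5'-dimethoxy-4',8''-oxyflavonolignan-7'',9''-diol | COc1cc(-c2cc(=O)c3c(O)cc(O)cc3o2)cc(OC)c1O[C@@H](CO)[C@@H](O)c1ccc(O)cc1 | target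

**Step count**
Total: 13 steps (2 to the aryne precursor, 8 to the acid, 3 from their union).
Longest linear sequence: 11 steps (steps 3 to 13, from 6).

**Steps most likely to fail**

Step 11. The aryl anion may be protonated before it reaches the carbonyl, so the reaction stops at simple O-arylation. The cesium propiolate may also lose CO2 on heating, or the acylphenoxide may close in the five-membered mode. The fallback sets out from phenol 1 and alkyne 18 and comes back at 23 without an aryne. Phenol 1 is iodinated ortho to the hydroxyl (NIS, CH2Cl2, 0 °C) to give 3,5-bis(benzyloxy)-2-iodophenol F1. F1, alkyne 18 and CO are then joined in a carbonylative Sonogashira annulation (PdCl2(dppf), Et2NH, CO, 120 °C), in which the secondary amine acts as base and steers the closure to the six-membered ring.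

Step 1. Bromination para to the hydroxyl, at C4 between the two benzyloxy groups, and twofold bromination may compete with attack at C2. The fallback sets out from 1 and comes back at 5, bypassing 2 to 4, with the position fixed by directed ortho-metalation. Isopropyl isocyanate and Et3N convert 1 into 3,5-bis(benzyloxy)phenyl N-(propan-2-yl)carbamate F2. Lithiation (TMSOTf, TMEDA; n-BuLi, TMEDA, −78 °C; TMSCl; acidic work-up) occurs at the carbon between the carbamate and a benzyloxy group, the doubly activated site, and gives 3,5-bis(benzyloxy)-2-(trimethylsilyl)phenyl N-(propan-2-yl)carbamate F3. DBU and Et2NH in MeCN cleave the carbamate to 3,5-bis(benzyloxy)-2-(trimethylsilyl)phenol F4, which is triflated in the same flask with PhNTf2 to give 5.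

Step 13. Once the 4''-phenol is unveiled, the free benzylic C7''–OH may be lost by hydrogenolysis through a para-quinone methide on the catalyst. The fallback sets out from 23 and comes back at 25 with the two deprotections in reverse order, so that the benzylic oxygen is still a dioxane ring oxygen during the reduction. Hydrogenolysis of 23 (H2, Pd/C, THF–MeOH, rt) gives 5,7-dihydroxy-2-(4-{[(4S,5S)-4-(4-hydroxyphenyl)-2,2-dimethyl-1,3-dioxan-5-yl]oxy}-3,5-dimethoxyphenyl)-4H-chromen-4-one F5. The acetonide of F5 is then hydrolysed with aqueous acetic acid at ambient temperature to give 25.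

**Further compounds**
F1 | step 11 | 3,5-bis(benzyloxy)-2-iodophenol | Oc1cc(OCc2ccccc2)cc(OCc2ccccc2)c1I
F2 | step 1 | 3,5-bis(benzyloxy)phenyl N-(propan-2-yl)carbamate | CC(C)NC(=O)Oc1cc(OCc2ccccc2)cc(OCc2ccccc2)c1
F3 | step 1 | 3,5-bis(benzyloxy)-2-(trimethylsilyl)phenyl N-(propan-2-yl)carbamate | CC(C)NC(=O)Oc1cc(OCc2ccccc2)cc(OCc2ccccc2)c1[Si](C)(C)C
F4 | step 1 | 3,5-bis(benzyloxy)-2-(trimethylsilyl)phenol | Oc1cc(OCc2ccccc2)cc(OCc2ccccc2)c1[Si](C)(C)C
F5 | step 13 | 5,7-dihydroxy-2-(4-{[(4S,5S)-4-(4-hydroxyphenyl)-2,2-dimethyl-1,3-dioxan-5-yl]oxy}-3,5-dimethoxyphenyl)-4H-chromen-4-one | COc1cc(-c2cc(=O)c3c(O)cc(O)cc3o2)cc(OC)c1O[C@@H](COC1(C)C)[C@@H](O1)c1ccc(O)cc1
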